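All constants were chosen freely.

The constants come first: the scavenger takes leaving ligand at 2.3 M⁻¹ s⁻¹, so free leaving ligand has a half-life of 2.8 s by that step with the scavenger as charged, far shorter than the 4.6 min half-life of the starting complex by the forward first exchange alone, which runs at 0.023 M⁻¹ s⁻¹. With half-lives so far apart, you may set release equal to scavenging, the quasi-steady state.

starting complex 0.073 M; incoming ligand 0.109 M; scavenger 0.109 M; time 15 min

1. part of the starting complex that has reacted at 15 min
2. share of the unused incoming ligand that is free and not bound as idle adduct, at 15 min

- percent here means starting complex units held: one self-condensation product or side product counts as two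
- what is said of leaving ligand includes idle adduct
- two of one species on the left: rate k times its square, two consumed each time
- run time (flask): 15 min

    complex with two exchanged + incoming ligand ⇌ leaving ligand + complex with three exchanged (K1 = 1.1, k1 = 0.030 M⁻¹ s⁻¹)
    scavenger + leaving ligand → scavenged by-product (k2 = 2.3 M⁻¹ s⁻¹)
    leaving ligand + incoming ligand ⇌ idle adduct, settled at all times (K3 = 97 M⁻¹)
    complex with one exchanged + incoming ligand ⇌ leaving ligand + complex with two exchanged (K4 = 1.1, k4 = 0.049 M⁻¹ s⁻¹)
    starting complex + incoming ligand ⇌ leaving ligand + complex with one exchanged (K5 = 1.7, k5 = 0.023 M⁻¹ s⁻¹)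
    complex with three exchanged + incoming ligand ⇌ leaving ligand + complex with four exchanged (K6 = 1.2, k6 = 0.038 M⁻¹ s⁻¹)
    starting complex + complex with one exchanged → side product (k7 = 0.012 M⁻¹ s⁻¹)
    2 starting complex → self-condensation product (k8 = 0.0051 M⁻¹ s⁻¹)

Each exchange spends one incoming ligand and frees one leaving ligand, which then spends one scavenger. The two were charged alike, so [incoming ligand] and [scavenger] fall together and roughly cancel in that balance. The later exchanges have larger constants, so I let them make up for the falling starting complex and keep its charge. That gives 7.30 × 10⁻⁴ M for the hold level, the first-exchange constant times the starting-complex charge over the scavenging constant.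

The idle-adduct balance makes the free share of unused incoming ligand 1/(1 + K[leaving ligand]), with K its equilibrium constant, 97 M⁻¹, so the share is 93.4%. But free incoming ligand is what exchanges, so put that share back: the level becomes 6.82 × 10⁻⁴ M and the share 93.8%. The part reacted needs the whole chain, and my reckoning stops short of it.

The forecast gives 77% (71% to 82%) reacted and 93% free (89% to 96%), its scavenger being “fast enough to hold free leaving ligand”.

The flask gives 77.7% reacted and 94.1% free, both inside those ranges.

In this flask [leaving ligand] reads 6.61 × 10⁻⁴ M at 1.50 min and 6.42 × 10⁻⁴ M at 15.0 min, against the reckoned level of 6.82 × 10⁻⁴ M, while scavenger has dropped to 24% of its charge and incoming ligand to 21%. Now take the neighbour flask with 0.018 M of starting complex, its other two charges unchanged: the hold level becomes 1.80 × 10⁻⁴ M and the free share 98.3%. That neighbour flask reads [leaving ligand] 1.83 × 10⁻⁴ M at 15.0 min and a free share of 98.3%.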